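**Retrosynthetic overview**
Labels: unit 1 = ring A (benzo), ring C (pyranone), ring B (4-methoxyphenyl on C2). Unit 2 = ring D (benzo), ring E (pyranone), ring F (4-hydroxyphenyl on C2''). The units are joined by C3 (ring C)–C6'' (ring D), a bond flanked by the C2 aryl group, C4=O, O5'' and O7''.
Feature used: C2 and C3 of ring C are neighbouring sp2 carbons that hold ring B and ring D, so together they are the two carbons of a ring-D/ring-B diarylalkyne. The crowded C3–C6'' bond is therefore laid down early as an aryl–alkynyl bond, where ortho substituents cost nothing.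
Key disconnection: ring C is opened at C3–C4 and O1–C2, giving 2-hydroxy-4,6-dimethoxybenzaldehyde (ring A, C4, O1) and that alkyne. The forward reaction is a rhodium-catalysed oxidative [4+2] annulation through the aldehyde C–H bond.
Ring E is opened at O1''–C2'' and C2''–C3'' (Baker–Venkataraman sequence with 4-(benzyloxy)benzoyl chloride) and at C4''–C4a'' (iodination and Stille acetylation next to the one phenol freed from its MOM group).
Ring order: rings A, B, D and F are bought, ring C is formed in step 5 and ring E in step 11. BCl3 finally removes three benzyl ethers and the peri 5-methyl ether.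

Key step: step 5

Remark: the SMILES carries no stereodescriptor. Rotation about the C3–C6'' axis may be hindered, but no axial configuration is specified, so none is controlled.

**Step 1**
Reactants: 1 3,5-dibenzyloxyphenol
Product: 3 2,6-bis(benzyloxy)-4-hydroxybenzaldehyde, via iminium chloride 2 (not isolated)
Conditions: POCl3 (1.5 equiv), DMF, 0 °C → rt; then H2O
Reagents that add atoms: N,N-dimethylformamide CN(C)C=O; water O
Why: Vilsmeier–Haack formylation: the chloroiminium ion attacks the phloroglucinol-type ring mainly at the carbon para to the free hydroxyl, as is known for 3,5-dimethoxyphenol, water then hydrolyses iminium salt 2, and the minor hydrogen-bonded ortho-hydroxy aldehyde is much less polar and should be removable by chromatography or trituration.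

**Step 2**
Reactants: 3 2,6-bis(benzyloxy)-4-hydroxybenzaldehyde
Product: 4 2,6-bis(benzyloxy)-4-(methoxymethoxy)benzaldehyde
Conditions: MOMCl, i-Pr2NEt, CH2Cl2, 0 °C → rt
Reagents that add atoms: chloromethyl methyl ether COCCl
Why: O-alkylation of the acidic para-formyl phenol (MOM acetal protection) is routine, marks the oxygen that will become O1'' of ring E, and touches neither the aldehyde nor the benzyl ethers.

**Step 3**
Reactants: 4 2,6-bis(benzyloxy)-4-(methoxymethoxy)benzaldehyde
Product: 5 1,3-bis(benzyloxy)-2-ethynyl-5-(methoxymethoxy)benzene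
Conditions: dimethyl (1-diazo-2-oxopropyl)phosphonate, K2CO3, MeOH–THF, rt
Reagents that add atoms: dimethyl (1-diazo-2-oxopropyl)phosphonate COP(=O)(OC)C(=[N+]=[N-])C(C)=O
Why: Seyferth–Gilbert homologation in the Ohira–Bestmann form: methanolysis frees the diazomethylphosphonate anion, which olefinates the aldehyde, and the diazoalkene loses N2 with a 1,2-hydrogen shift to the terminal alkyne under conditions mild enough for MOM and benzyl ethers.

**Step 4**
Reactants: 5 1,3-bis(benzyloxy)-2-ethynyl-5-(methoxymethoxy)benzene; 6 4-iodoanisole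
Product: 7 1,3-bis(benzyloxy)-5-(methoxymethoxy)-2-[(4-methoxyphenyl)ethynyl]benzene
Conditions: PdCl2(PPh3)2 (2 mol %), CuI (4 mol %), Et3N–THF, degassed, rt → 50 °C
Reagents that add atoms: none
Why: Sonogashira coupling: zerovalent palladium adds oxidatively to the unhindered iodide 6 and the copper acetylide of 5 carries the crowded ring, so the two ortho benzyloxy groups sit two atoms away from the reacting centre.

**Step 5**
Reactants: 7 1,3-bis(benzyloxy)-5-(methoxymethoxy)-2-[(4-methoxyphenyl)ethynyl]benzene; 8 2-hydroxy-4,6-dimethoxybenzaldehyde (1.5 equiv)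
Product: 9 3-[2,6-bis(benzyloxy)-4-(methoxymethoxy)phenyl]-5,7-dimethoxy-2-(4-methoxyphenyl)chromen-4-one
Conditions: [Cp*RhCl2]2 (5 mol %), Cu(OAc)2 (2.2 equiv), o-xylene, 120 °C, N2
Reagents that add atoms: none
Why: Acetate exchange places the phenoxide of 8 on trivalent rhodium and the formyl C–H is cleaved by concerted metalation–deprotonation to a five-membered acyl rhodacycle; syn insertion of alkyne 7 into the Rh–acyl bond makes C3–C4, C–O reductive elimination from the resulting seven-membered oxarhodacycle makes O1–C2, and two equivalents of Cu(OAc)2 return monovalent rhodium to the trivalent state. The closest known reaction type is the rhodium-catalysed oxidative [4+2] annulation of salicylaldehydes with internal diarylalkynes to 2,3-diarylchromones. Ring C is the only ring closed, as a six-membered pyranone, by intermolecular insertion followed by reductive elimination that contracts the seven-membered metallacycle to the six-membered heterocycle, and no stereocentre is created. The step needs one orientation of insertion, acyl to the alkyne carbon that bears ring D: the two ortho and one para oxygen donors of ring D stay conjugated with the cylindrical alkyne π system whatever the twist of the ring and outweigh the single methoxy group of ring B, so electron density builds up on the anisyl-bearing carbon, the electrophilic metal bonds there, and the migrating acyl group goes to the electron-poorer carbon next to ring D. This electronic preference works against the steric preference for the bulkier aryl group next to rhodium, so the isomer with rings B and D exchanged is the expected by-product and would have to be separated and identified by long-range C–H correlation from the ring-B ortho protons to C2. Benzyl, methyl and MOM ethers offer no competing directing group and should tolerate Cu(OAc)2 and the liberated acetic acid in an aprotic solvent, and partial loss of MOM would only anticipate step 6.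

**Step 6**
Reactants: 9 3-[2,6-bis(benzyloxy)-4-(methoxymethoxy)phenyl]-5,7-dimethoxy-2-(4-methoxyphenyl)chromen-4-one
Product: 10 3-[2,6-bis(benzyloxy)-4-hydroxyphenyl]-5,7-dimethoxy-2-(4-methoxyphenyl)chromen-4-one
Conditions: HCl (cat.), MeOH–THF, 50 °C
Reagents that add atoms: none
Why: Acid-catalysed acetal exchange removes the MOM group while aryl benzyl ethers, aryl methyl ethers and the chromone are stable to dilute methanolic HCl, so only the oxygen para to the biaryl bond (the future O1'') is freed.

**Step 7**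
Reactants: 10 3-[2,6-bis(benzyloxy)-4-hydroxyphenyl]-5,7-dimethoxy-2-(4-methoxyphenyl)chromen-4-one
Product: 11 3-[2,6-bis(benzyloxy)-4-hydroxy-3-iodophenyl]-5,7-dimethoxy-2-(4-methoxyphenyl)chromen-4-one
Conditions: NIS (1.0 equiv), CH2Cl2–MeCN, −20 → 0 °C, dark
Reagents that add atoms: N-iodosuccinimide O=C1CCC(=O)N1I
Why: Electrophilic aromatic iodination: ring D is the only ring with a free phenol and three oxygen donors and so reacts far faster than the carbonyl-deactivated rings A and B, its two open carbons (both ortho to the hydroxyl) lead to the same constitution, and one equivalent of NIS at low temperature limits double iodination.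

**Step 8**
Reactants: 11 3-[2,6-bis(benzyloxy)-4-hydroxy-3-iodophenyl]-5,7-dimethoxy-2-(4-methoxyphenyl)chromen-4-one
Product: 13 3-[3-acetyl-2,6-bis(benzyloxy)-4-hydroxyphenyl]-5,7-dimethoxy-2-(4-methoxyphenyl)chromen-4-one, via enol ether 12 (not isolated)
Conditions: tributyl(1-ethoxyvinyl)stannane (1.5 equiv), PdCl2(PPh3)2 (5 mol %), toluene, 100 °C; then 1 M HCl, THF, rt
Reagents that add atoms: tributyl(1-ethoxyvinyl)stannane CCCC[Sn](CCCC)(CCCC)C(=C)OCC; water O
Why: Stille coupling with an acetyl-anion equivalent followed by mild hydrolysis of enol ether 12 installs the acetyl group without the Lewis acid that a Friedel–Crafts or Fries acetylation would need and that would endanger the benzyl ether next to the new carbonyl.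

**Step 9**
Reactants: 13 3-[3-acetyl-2,6-bis(benzyloxy)-4-hydroxyphenyl]-5,7-dimethoxy-2-(4-methoxyphenyl)chromen-4-one; 14 4-(benzyloxy)benzoyl chloride
Product: 15 2-acetyl-3,5-bis(benzyloxy)-4-[5,7-dimethoxy-2-(4-methoxyphenyl)-4-oxochromen-3-yl]phenyl 4-(benzyloxy)benzoate
Conditions: Et3N, DMAP (cat.), CH2Cl2, 0 °C → rt
Reagents that add atoms: none
Why: DMAP-catalysed esterification of the single phenol is the first stage of the Baker–Venkataraman sequence, the nucleophilic catalyst overcoming the hydrogen bond of the phenol to the acetyl group.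

**Step 10**
Reactants: 15 2-acetyl-3,5-bis(benzyloxy)-4-[5,7-dimethoxy-2-(4-methoxyphenyl)-4-oxochromen-3-yl]phenyl 4-(benzyloxy)benzoate
Product: 16 1-{2,4-bis(benzyloxy)-3-[5,7-dimethoxy-2-(4-methoxyphenyl)-4-oxochromen-3-yl]-6-hydroxyphenyl}-3-[4-(benzyloxy)phenyl]propane-1,3-dione
Conditions: t-BuOK (2.5 equiv), THF, 0 °C → rt; then AcOH
Reagents that add atoms: none
Why: Baker–Venkataraman rearrangement: the methyl ketone enolate attacks the neighbouring aryl ester through a six-membered transition state and expels the phenoxide, formation of the stabilised diketonate drives the O-to-C acyl shift, and a hindered alkoxide avoids hydroxide attack at C2 of ring C.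

**Step 11**
Reactants: 16 1-{2,4-bis(benzyloxy)-3-[5,7-dimethoxy-2-(4-methoxyphenyl)-4-oxochromen-3-yl]-6-hydroxyphenyl}-3-[4-(benzyloxy)phenyl]propane-1,3-dione
Product: 17 5,7-bis(benzyloxy)-2-[4-(benzyloxy)phenyl]-6-[5,7-dimethoxy-2-(4-methoxyphenyl)-4-oxochromen-3-yl]chromen-4-one
Conditions: p-TsOH·H2O (20 mol %), toluene, 90 °C
Reagents that add atoms: none
Why: Acid-catalysed cyclodehydration: the only free phenol adds to the aroyl carbonyl to a six-membered hemiketal and water is lost to give pyranone ring E, and because O5'' stays benzylated the closure can only run through O1'', which fixes the 6''-linkage and excludes the 8''-linked isomer.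

**Step 12**
Reactants: 17 5,7-bis(benzyloxy)-2-[4-(benzyloxy)phenyl]-6-[5,7-dimethoxy-2-(4-methoxyphenyl)-4-oxochromen-3-yl]chromen-4-one
Product: 18 5,7-dihydroxy-6-[5-hydroxy-7-methoxy-2-(4-methoxyphenyl)-4-oxochromen-3-yl]-2-(4-hydroxyphenyl)chromen-4-one (CNP0273448.0)
Conditions: BCl3 (1 M in CH2Cl2, 8 equiv), pentamethylbenzene (6 equiv), CH2Cl2, −78 °C → rt; then H2O
Reagents that add atoms: none
Why: Lewis-acid ether cleavage: BCl3 with pentamethylbenzene as a non-basic benzyl-cation trap removes aryl benzyl ethers at low temperature, on warming the boron chelate between C4=O and O5 cleaves the peri methyl ether, and the non-chelated 7- and 4'-methyl ethers are of the kind known to resist BCl3.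

**Compound list**
1 | 3,5-dibenzyloxyphenol | Oc1cc(OCc2ccccc2)cc(OCc2ccccc2)c1 | starting material
2 | [2,6-bis(benzyloxy)-4-hydroxybenzylidene]dimethyliminium chloride | C[N+](C)=Cc1c(OCc2ccccc2)cc(O)cc1OCc1ccccc1.[Cl-] | intermediate
3 | 2,6-bis(benzyloxy)-4-hydroxybenzaldehyde | O=Cc1c(OCc2ccccc2)cc(O)cc1OCc1ccccc1 | intermediate
4 | 2,6-bis(benzyloxy)-4-(methoxymethoxy)benzaldehyde | COCOc1cc(OCc2ccccc2)c(C=O)c(OCc2ccccc2)c1 | intermediate
5 | 1,3-bis(benzyloxy)-2-ethynyl-5-(methoxymethoxy)benzene | COCOc1cc(OCc2ccccc2)c(C#C)c(OCc2ccccc2)c1 | intermediate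
6 | 4-iodoanisole | COc1ccc(I)cc1 | starting material
7 | 1,3-bis(benzyloxy)-5-(methoxymethoxy)-2-[(4-methoxyphenyl)ethynyl]benzene | COCOc1cc(OCc2ccccc2)c(C#Cc2ccc(OC)cc2)c(OCc2ccccc2)c1 | intermediate
8 | 2-hydroxy-4,6-dimethoxybenzaldehyde | COc1cc(O)c(C=O)c(OC)c1 | starting material
9 | 3-[2,6-bis(benzyloxy)-4-(methoxymethoxy)phenyl]-5,7-dimethoxy-2-(4-methoxyphenyl)chromen-4-one | COc1ccc(-c2oc3cc(OC)cc(OC)c3c(=O)c2-c2c(OCc3ccccc3)cc(OCOC)cc2OCc2ccccc2)cc1 | intermediate
10 | 3-[2,6-bis(benzyloxy)-4-hydroxyphenyl]-5,7-dimethoxy-2-(4-methoxyphenyl)chromen-4-one | COc1ccc(-c2oc3cc(OC)cc(OC)c3c(=O)c2-c2c(OCc3ccccc3)cc(O)cc2OCc2ccccc2)cc1 | intermediate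
11 | 3-[2,6-bis(benzyloxy)-4-hydroxy-3-iodophenyl]-5,7-dimethoxy-2-(4-methoxyphenyl)chromen-4-one | COc1ccc(-c2oc3cc(OC)cc(OC)c3c(=O)c2-c2c(OCc3ccccc3)cc(O)c(I)c2OCc2ccccc2)cc1 | intermediate
12 | 3-[2,6-bis(benzyloxy)-3-(1-ethoxyvinyl)-4-hydroxyphenyl]-5,7-dimethoxy-2-(4-methoxyphenyl)chromen-4-one | COc1ccc(-c2oc3cc(OC)cc(OC)c3c(=O)c2-c2c(OCc3ccccc3)cc(O)c(C(=C)OCC)c2OCc2ccccc2)cc1 | intermediate
13 | 3-[3-acetyl-2,6-bis(benzyloxy)-4-hydroxyphenyl]-5,7-dimethoxy-2-(4-methoxyphenyl)chromen-4-one | COc1ccc(-c2oc3cc(OC)cc(OC)c3c(=O)c2-c2c(OCc3ccccc3)cc(O)c(C(C)=O)c2OCc2ccccc2)cc1 | intermediate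
14 | 4-(benzyloxy)benzoyl chloride | O=C(Cl)c1ccc(OCc2ccccc2)cc1 | starting material
15 | 2-acetyl-3,5-bis(benzyloxy)-4-[5,7-dimethoxy-2-(4-methoxyphenyl)-4-oxochromen-3-yl]phenyl 4-(benzyloxy)benzoate | COc1ccc(-c2oc3cc(OC)cc(OC)c3c(=O)c2-c2c(OCc3ccccc3)cc(OC(=O)c3ccc(OCc4ccccc4)cc3)c(C(C)=O)c2OCc2ccccc2)cc1 | intermediate
16 | 1-{2,4-bis(benzyloxy)-3-[5,7-dimethoxy-2-(4-methoxyphenyl)-4-oxochromen-3-yl]-6-hydroxyphenyl}-3-[4-(benzyloxy)phenyl]propane-1,3-dione | COc1ccc(-c2oc3cc(OC)cc(OC)c3c(=O)c2-c2c(OCc3ccccc3)cc(O)c(C(=O)CC(=O)c3ccc(OCc4ccccc4)cc3)c2OCc2ccccc2)cc1 | intermediate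
17 | 5,7-bis(benzyloxy)-2-[4-(benzyloxy)phenyl]-6-[5,7-dimethoxy-2-(4-methoxyphenyl)-4-oxochromen-3-yl]chromen-4-one | COc1ccc(-c2oc3cc(OC)cc(OC)c3c(=O)c2-c2c(OCc3ccccc3)cc3oc(-c4ccc(OCc5ccccc5)cc4)cc(=O)c3c2OCc2ccccc2)cc1 | intermediate
18 | 5,7-dihydroxy-6-[5-hydroxy-7-methoxy-2-(4-methoxyphenyl)-4-oxochromen-3-yl]-2-(4-hydroxyphenyl)chromen-4-one | COc1ccc(-c2oc3cc(OC)cc(O)c3c(=O)c2-c2c(O)cc3oc(-c4ccc(O)cc4)cc(=O)c3c2O)cc1 | target

**Total step count:** 12. **Longest linear sequence:** 12 steps (1 → 18).

**Steps most likely to fail**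

Step 5. Three things may go wrong.
- The alkyne may insert in the reverse orientation, with steric control overriding the electronic bias. Coordination of an ortho benzyloxy oxygen to rhodium could help this.
- The doubly flanked alkyne may bind so slowly that the acyl rhodacycle decarbonylates.
- The free acid formed may strip the MOM group early.

The fallback sets out from 4 and comes back at 9. It makes the C3–ring D bond by cross-coupling, so that the halide position fixes the regiochemistry.
- Pinnick oxidation of 4 (NaClO2, NaH2PO4, 2-methyl-2-butene, t-BuOH–H2O) should give 2,6-bis(benzyloxy)-4-(methoxymethoxy)benzoic acid F1.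
- Decarboxylative iodination (I2, K3PO4, MeCN, 100 °C), a reaction known for 2,6-dialkoxybenzoic acids, should give 1,3-bis(benzyloxy)-2-iodo-5-(methoxymethoxy)benzene F2, with iodine at the former carboxyl carbon.
- Iodine–magnesium exchange (i-PrMgCl·LiCl, THF, 0 °C) and a quench with 2-isopropoxy-4,4,5,5-tetramethyl-1,3,2-dioxaborolane should give 2-[2,6-bis(benzyloxy)-4-(methoxymethoxy)phenyl]-4,4,5,5-tetramethyl-1,3,2-dioxaborolane F3.
- Purchased 5,7-dimethoxy-2-(4-methoxyphenyl)chromen-4-one F4 is lithiated at C3 (LDA, THF, −78 °C) and quenched with I2 to 3-iodo-5,7-dimethoxy-2-(4-methoxyphenyl)chromen-4-one F5.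
- Suzuki–Miyaura coupling of F3 with F5 (Pd(OAc)2, SPhos, K3PO4, toluene–H2O, 100 °C) should give 9, at the price of a hindered biaryl coupling.

Step 1. Attack ortho to the hydroxyl may compete more strongly than in the dimethyl ether series, because the two benzyloxy groups crowd the para carbon. The fallback sets out from 1 and comes back at 3. It replaces the intrinsic para preference by a steric blocking group.
- 1 is silylated (TIPSCl, imidazole, DMF) to [3,5-bis(benzyloxy)phenoxy]triisopropylsilane F6.
- The bulky silyl group shields both carbons next to its oxygen, so Vilsmeier–Haack formylation (POCl3, DMF; then H2O) is steered to the carbon between the two benzyloxy groups. This should give 2,6-bis(benzyloxy)-4-(triisopropylsilyloxy)benzaldehyde F7.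
- TBAF in THF at 0 °C then frees 3.

Step 12. Cleavage of the non-chelated benzyl ethers may stay incomplete at temperatures the 7- and 4'-methyl ethers survive. Escaped benzyl cations may re-alkylate ring A or ring D. Prolonged warming may start to remove the wrong methyl ethers. The fallback sets out from 17 and comes back at 18, and it separates the two tasks.
- Neutral hydrogenolysis (H2, Pd/C, THF–MeOH, rt) removes all three benzyl groups without any carbocation. It should give 6-[5,7-dimethoxy-2-(4-methoxyphenyl)-4-oxochromen-3-yl]-5,7-dihydroxy-2-(4-hydroxyphenyl)chromen-4-one F8.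
- Chelation-controlled demethylation with AlCl3 in MeCN at 70 °C followed by aqueous HCl, the classical selective cleavage of a flavone 5-methyl ether, then gives 18.

**Further compounds**
F1 | step 5 | 2,6-bis(benzyloxy)-4-(methoxymethoxy)benzoic acid | COCOc1cc(OCc2ccccc2)c(C(=O)O)c(OCc2ccccc2)c1
F2 | step 5 | 1,3-bis(benzyloxy)-2-iodo-5-(methoxymethoxy)benzene | COCOc1cc(OCc2ccccc2)c(I)c(OCc2ccccc2)c1
F3 | step 5 | 2-[2,6-bis(benzyloxy)-4-(methoxymethoxy)phenyl]-4,4,5,5-tetramethyl-1,3,2-dioxaborolane | COCOc1cc(OCc2ccccc2)c(B2OC(C)(C)C(C)(C)O2)c(OCc2ccccc2)c1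
F4 | step 5 | 5,7-dimethoxy-2-(4-methoxyphenyl)chromen-4-one (purchased) | COc1ccc(-c2cc(=O)c3c(OC)cc(OC)cc3o2)cc1
F5 | step 5 | 3-iodo-5,7-dimethoxy-2-(4-methoxyphenyl)chromen-4-one | COc1ccc(-c2oc3cc(OC)cc(OC)c3c(=O)c2I)cc1
F6 | step 1 | [3,5-bis(benzyloxy)phenoxy]triisopropylsilane | CC(C)[Si](Oc1cc(OCc2ccccc2)cc(OCc2ccccc2)c1)(C(C)C)C(C)C
F7 | step 1 | 2,6-bis(benzyloxy)-4-(triisopropylsilyloxy)benzaldehyde | CC(C)[Si](Oc1cc(OCc2ccccc2)c(C=O)c(OCc2ccccc2)c1)(C(C)C)C(C)C
F8 | step 12 | 6-[5,7-dimethoxy-2-(4-methoxyphenyl)-4-oxochromen-3-yl]-5,7-dihydroxy-2-(4-hydroxyphenyl)chromen-4-one | COc1ccc(-c2oc3cc(OC)cc(OC)c3c(=O)c2-c2c(O)cc3oc(-c4ccc(O)cc4)cc(=O)c3c2O)cc1
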